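**Retrosynthetic overview**
1. Target 32 comes from C8 desilylation, C6 acylation and hydroxyl-directed C4–C5 epoxidation of the (1(10)E,4E)-germacradien-6-ol 28; the oxirane is the second and last ring formed.
2. The ten-membered carbocycle (first ring) is closed at C2–C3 by intramolecular alkylation of a C2 allyl sulfone anion with a C3 allylic chloride, then reductive desulfonylation.
3. C8–C9 comes from a chelation-controlled vinylogous Mukaiyama aldol of C8 aldehyde 14 with silyl dienolate 17, which sets C8 and installs the E-C1=C10 olefin.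
4. C6–C7 (key fragment union) comes from an Evans syn-aldol of N-isovaleryl oxazolidinone 8 with enal 5, which sets C6 and C7.
5. Building blocks: prenyl acetate, isovaleryl chloride, (S)-4-benzyloxazolidinone, methyl 3-methylbut-2-enoate, 3,4,5-trimethoxybenzoyl chloride.

Assumption: atom labels C1–C15 are germacrane numbering of the target (ring C1–C10; E-olefin C1=C10; epoxide C4–C5; ester carbinol C6; CH–i-Pr C7; free carbinol C8; methyls C14 on C10 and C15 on C4) and are used for all intermediates.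

**Route**

Step 1
Reactants: 1 prenyl acetate (3-methylbut-2-en-1-yl acetate)
Product: 2 (2E)-4-hydroxy-3-methylbut-2-en-1-yl acetate
Conditions: SeO2 (0.3 equiv), t-BuOOH (70% aq., 3 equiv), salicylic acid (cat.), DCM, rt
Reagents that add atoms: tert-butyl hydroperoxide, CC(C)(C)OO
Why: Riley allylic oxidation (ene reaction then 2,3-sigmatropic shift) hydroxylates only the methyl group trans to the CH2OAc chain, so the E geometry later needed for C4=C5 is fixed here.

Step 2
Reactants: 2 (2E)-4-hydroxy-3-methylbut-2-en-1-yl acetate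
Product: 3 (2E)-4-[(tert-butyldimethylsilyl)oxy]-3-methylbut-2-en-1-yl acetate
Conditions: TBSCl, imidazole, DMF, 0 °C → rt
Reagents that add atoms: tert-butyldimethylsilyl chloride, CC(C)(C)[Si](C)(C)Cl
Why: Standard silylation of the primary allylic alcohol (future C3–O) gives an ether that survives every step up to its selective removal in step 16.

Step 3
Reactants: 3 (2E)-4-[(tert-butyldimethylsilyl)oxy]-3-methylbut-2-en-1-yl acetate
Product: 4 (2E)-4-[(tert-butyldimethylsilyl)oxy]-3-methylbut-2-en-1-ol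
Conditions: K2CO3 (cat.), MeOH, 0 °C
Reagents that add atoms: none
Why: Base-catalysed transesterification removes the acetate while the silyl ether and olefin geometry are untouched.

Step 4
Reactants: 4 (2E)-4-[(tert-butyldimethylsilyl)oxy]-3-methylbut-2-en-1-ol
Product: 5 (2E)-4-[(tert-butyldimethylsilyl)oxy]-3-methylbut-2-enal
Conditions: MnO2 (activated, excess), DCM, rt
Reagents that add atoms: none
Why: Chemoselective MnO2 oxidation of the allylic alcohol gives the enal (C6 aldehyde) without over-oxidation or E/Z isomerisation.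

Step 5
Reactants: 6 (4S)-4-benzyl-1,3-oxazolidin-2-one, 7 3-methylbutanoyl chloride
Product: 8 (4S)-4-benzyl-3-(3-methylbutanoyl)-1,3-oxazolidin-2-one
Conditions: Et3N, DMAP (cat.), DCM, 0 °C → rt
Reagents that add atoms: none
Why: DMAP-catalysed N-acylation of the oxazolidinone installs the chiral auxiliary on the isovaleryl unit that becomes C7, C8 and the isopropyl group.

Step 6
Reactants: 8 (4S)-4-benzyl-3-(3-methylbutanoyl)-1,3-oxazolidin-2-one, 5 (2E)-4-[(tert-butyldimethylsilyl)oxy]-3-methylbut-2-enal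
Product: 10 (4S)-4-benzyl-3-[(2S,3R,4E)-6-[(tert-butyldimethylsilyl)oxy]-3-hydroxy-5-methyl-2-(propan-2-yl)hex-4-enoyl]-1,3-oxazolidin-2-one, via dibutylboron Z-enolate 9 (not isolated)
Conditions: Bu2BOTf, i-Pr2NEt, DCM, 0 °C; 5, −78 → 0 °C; then pH 7 buffer, MeOH, 30% H2O2, 0 °C
Reagents that add atoms: none
Why: Evans syn-aldol in which the Z-boron enolate reacts through a chair Zimmerman–Traxler transition state on the face away from the benzyl group, forming the C6–C7 bond and setting the C6 carbinol and C7 isopropyl centres as the 2S,3R syn pair.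

Step 7
Reactants: 10 Evans syn-aldol adduct
Product: 11 (2R,3R,4E)-6-[(tert-butyldimethylsilyl)oxy]-5-methyl-2-(propan-2-yl)hex-4-ene-1,3-diol
Conditions: LiBH4, MeOH (1 equiv), THF, 0 °C
Reagents that add atoms: none
Why: Reductive cleavage of the imide by LiBH4 gives the 1,3-diol (C8 primary, C6 secondary) without epimerising C7 and returns auxiliary 6 for reuse.

Step 8
Reactants: 11 (2R,3R,4E)-6-[(tert-butyldimethylsilyl)oxy]-5-methyl-2-(propan-2-yl)hex-4-ene-1,3-diol
Product: 12 (2S,4R,5R)-4-[(1E)-3-[(tert-butyldimethylsilyl)oxy]-2-methylprop-1-en-1-yl]-2-(4-methoxyphenyl)-5-(propan-2-yl)-1,3-dioxane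
Conditions: 4-MeOC6H4CH(OMe)2, PPTS (cat.), DCM, rt
Reagents that add atoms: 4-methoxybenzaldehyde dimethyl acetal, COc1ccc(C(OC)OC)cc1
Why: Thermodynamic acetalisation of the 1,3-diol under very mild acid gives the p-methoxybenzylidene acetal with the aryl group equatorial and cis to the C6 alkenyl group, avoiding direct O-alkylation of the sensitive allylic alcohol.

Step 9
Reactants: 12 p-methoxybenzylidene acetal
Product: 13 (2R,3R,4E)-6-[(tert-butyldimethylsilyl)oxy]-3-[(4-methoxybenzyl)oxy]-5-methyl-2-(propan-2-yl)hex-4-en-1-ol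
Conditions: i-Bu2AlH (3 equiv), DCM, −78 → 0 °C
Reagents that add atoms: none
Why: Regioselective reductive acetal opening, in which aluminium binds the less hindered primary oxygen and hydride cleaves that C–O bond, leaves the PMB ether on the secondary C6 oxygen and frees the C8 primary alcohol.

Step 10
Reactants: 13 C6 PMB ether primary alcohol
Product: 14 (2S,3R,4E)-6-[(tert-butyldimethylsilyl)oxy]-3-[(4-methoxybenzyl)oxy]-5-methyl-2-(propan-2-yl)hex-4-enal
Conditions: Dess–Martin periodinane, DCM, 0 °C → rt, used crude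
Reagents that add atoms: none
Why: Dess–Martin oxidation gives the α-branched β-alkoxy aldehyde (C8) under non-basic conditions, so C7 does not epimerise and the PMB ether does not eliminate.

Step 11
Reactants: 15 methyl 3-methylbut-2-enoate
Product: 17 1-methoxy-3-methyl-1-(trimethylsilyloxy)buta-1,3-diene, via lithium dienolate 16 (not isolated)
Conditions: LiN(i-Pr)2, THF, −78 °C; Me3SiCl, −78 °C → rt
Reagents that add atoms: chlorotrimethylsilane, C[Si](C)(C)Cl
Why: Kinetic γ-deprotonation of the senecioate and O-silylation give the vinylogous silyl ketene acetal that serves as the C9–C10(C14)–C1–C2 nucleophile.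

Step 12
Reactants: 14 C8 aldehyde, 17 1-methoxy-3-methyl-1-(trimethylsilyloxy)buta-1,3-diene
Product: 18 methyl (2E,5R,6R,7R,8E)-10-[(tert-butyldimethylsilyl)oxy]-5-hydroxy-7-[(4-methoxybenzyl)oxy]-3,9-dimethyl-6-(propan-2-yl)deca-2,8-dienoate
Conditions: MgBr2·OEt2 (3 equiv), DCM, −78 → −30 °C; work-up with 10% citric acid/MeOH
Reagents that add atoms: none
Why: Chelation-controlled vinylogous Mukaiyama aldol in which MgBr2 bridges the aldehyde and C6 PMB-ether oxygens and the dienolate γ-carbon attacks the chelate face opposite the cis-disposed C7 isopropyl and C6 alkenyl groups, giving the anti-Felkin 1,3-anti C8 carbinol and, through the s-trans diene, the E-enoate (any Z-isomer lactonises and is removed).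

Step 13
Reactants: 18 C8 alcohol enoate
Product: 19 methyl (2E,5R,6S,7R,8E)-5,10-bis[(tert-butyldimethylsilyl)oxy]-7-[(4-methoxybenzyl)oxy]-3,9-dimethyl-6-(propan-2-yl)deca-2,8-dienoate
Conditions: TBSOTf, 2,6-lutidine, DCM, −78 → 0 °C
Reagents that add atoms: tert-butyldimethylsilyl triflate, CC(C)(C)[Si](C)(C)OS(=O)(=O)C(F)(F)F
Why: Silyl triflate protects the hindered secondary C8 hydroxyl as a robust TBS ether that is kept until the last step.

Step 14
Reactants: 19 bis-silyl enoate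
Product: 20 (2E,5R,6S,7R,8E)-5,10-bis[(tert-butyldimethylsilyl)oxy]-7-[(4-methoxybenzyl)oxy]-3,9-dimethyl-6-(propan-2-yl)deca-2,8-dien-1-ol
Conditions: i-Bu2AlH (2.5 equiv), DCM, −78 °C
Reagents that add atoms: none
Why: 1,2-Reduction of the enoate by i-Bu2AlH gives the E-allylic alcohol (C2–OH) without touching silyl or PMB ethers.

Step 15
Reactants: 20 C2 allylic alcohol
Product: 22 {[(2E,5R,6S,7R,8E)-5,10-bis[(tert-butyldimethylsilyl)oxy]-7-[(4-methoxybenzyl)oxy]-3,9-dimethyl-6-(propan-2-yl)deca-2,8-dien-1-yl]sulfonyl}benzene, via allylic chloride 21 (not isolated)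
Conditions: MsCl, LiCl, 2,4,6-collidine, DMF, 0 °C; then PhSO2Na, rt
Reagents that add atoms: sodium benzenesulfinate, [Na+].[O-]S(=O)c1ccccc1
Why: Mesylation with in situ chloride displacement gives the primary allylic chloride without allylic transposition, and S-alkylation of the sulfinate (SN2) gives the thermodynamically preferred primary E-allyl sulfone at C2.

Step 16
Reactants: 22 C2 allyl sulfone
Product: 23 (2E,4R,5S,6R,8E)-6-[(tert-butyldimethylsilyl)oxy]-4-[(4-methoxybenzyl)oxy]-2,8-dimethyl-10-(phenylsulfonyl)-5-(propan-2-yl)deca-2,8-dien-1-ol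
Conditions: CSA (10 mol%), MeOH/DCM (1:1), 0 °C
Reagents that add atoms: none
Why: Acid-catalysed methanolysis cleaves the unhindered primary allylic TBS ether (C3–O) far faster than the hindered secondary C8 TBS ether, and the PMB ether is inert.

Step 17
Reactants: 23 C3 allylic alcohol
Product: 24 {[(2E,5R,6S,7R,8E)-10-chloro-5-[(tert-butyldimethylsilyl)oxy]-7-[(4-methoxybenzyl)oxy]-3,9-dimethyl-6-(propan-2-yl)deca-2,8-dien-1-yl]sulfonyl}benzene
Conditions: MsCl, LiCl, 2,4,6-collidine, DMF, 0 °C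
Reagents that add atoms: lithium chloride, [Li+].[Cl-]
Why: The same mesylate-to-chloride exchange converts the C3 alcohol to the primary allylic chloride with retention of the E-C4=C5 geometry.

Step 18
Reactants: 24 chloro sulfone
Product: 26 (1(10)E,4E,6R,7S,8R)-6-[(4-methoxybenzyl)oxy]-2-(phenylsulfonyl)-8-[(tert-butyldimethylsilyl)oxy]germacra-1(10),4-diene as a mixture of C2 epimers, via potassium sulfonyl carbanion 25 (not isolated)
Conditions: KN(SiMe3)2 (1.3 equiv), THF, 2 mM, −78 → −20 °C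
Reagents that add atoms: none
Why: Intramolecular SN2 alkylation of the sulfonyl-stabilised allyl carbanion (α-attack) by the primary allylic chloride at high dilution forms the C2–C3 bond and the (E,E)-cyclodecadiene ring without touching C6, C7 or C8, and the new C2 centre is removed in the next step.

Step 19
Reactants: 26 macrocyclic sulfone
Product: 27 (1(10)E,4E,6R,7S,8R)-6-[(4-methoxybenzyl)oxy]-8-[(tert-butyldimethylsilyl)oxy]germacra-1(10),4-diene
Conditions: PdCl2(dppp) (10 mol%), LiBHEt3 (3 equiv), THF, 0 °C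
Reagents that add atoms: none
Why: In this palladium-catalysed reductive desulfonylation, zerovalent palladium formed in situ ionises the allylic sulfone and hydride is delivered to the less substituted C2 end of the π-allyl unit, which keeps the trisubstituted E-C1=C10 olefin in place.

Step 20
Reactants: 27 germacradiene PMB ether
Product: 28 (1(10)E,4E,6R,7S,8R)-8-[(tert-butyldimethylsilyl)oxy]germacra-1(10),4-dien-6-ol
Conditions: DDQ (1.3 equiv), DCM/pH 7 buffer (10:1), 0 °C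
Reagents that add atoms: none
Why: Oxidative PMB cleavage by DDQ under neutral buffered conditions frees the allylic C6 hydroxyl without the acid or heat that would trigger transannular cyclisation or Cope rearrangement of the germacradiene.

Step 21
Reactants: 28 germacradien-6-ol
Product: 29 (1(10)E,4R,5R,6S,7S,8R)-8-[(tert-butyldimethylsilyl)oxy]-4,5-epoxygermacr-1(10)-en-6-ol
Conditions: VO(acac)2 (5 mol%), t-BuOOH (1.5 equiv, decane), DCM, 0 °C
Reagents that add atoms: tert-butyl hydroperoxide, CC(C)(C)OO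
Why: Hydroxyl-directed epoxidation is confined to the allylic C4=C5 bond and delivers oxygen to the exposed outer face syn to the C6 hydroxyl in the A(1,3)-minimised conformer (H6 eclipsing the C4 methyl side), giving the threo 4R,5R epoxide while C1=C10 is untouched.

Step 22
Reactants: 29 epoxy alcohol, 30 3,4,5-trimethoxybenzoyl chloride
Product: 31 (1(10)E,4R,5R,6S,7S,8R)-8-[(tert-butyldimethylsilyl)oxy]-4,5-epoxygermacr-1(10)-en-6-yl 3,4,5-trimethoxybenzoate
Conditions: DMAP, Et3N, DCM, 0 °C → rt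
Reagents that add atoms: none
Why: DMAP-catalysed acylation of the only free hydroxyl (C6) with the aroyl chloride proceeds with retention at C6 and does not disturb the epoxide under these non-acidic conditions.

Step 23
Reactants: 31 C8 silyl ether of the target
Product: 32 (1(10)E,4R,5R,6S,7R,8R)-8-hydroxy-4,5-epoxygermacr-1(10)-en-6-yl 3,4,5-trimethoxybenzoate (CNP0279501.1)
Conditions: HF·pyridine, excess pyridine, THF, 0 °C → rt
Reagents that add atoms: none
Why: Buffered fluoride desilylation frees the C8 hydroxyl without an alkoxide that could shift the C6 ester to O8 and without enough acidity to open the epoxide across the ring, so all five stereocentres arrive unchanged.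

**Compound list**
1 | 3-methylbut-2-en-1-yl acetate (prenyl acetate) | CC(C)=CCOC(C)=O | starting material
2 | (2E)-4-hydroxy-3-methylbut-2-en-1-yl acetate | OC/C(C)=C/COC(C)=O | intermediate
3 | (2E)-4-[(tert-butyldimethylsilyl)oxy]-3-methylbut-2-en-1-yl acetate | CC(C)(C)[Si](C)(C)OC/C(C)=C/COC(C)=O | intermediate
4 | (2E)-4-[(tert-butyldimethylsilyl)oxy]-3-methylbut-2-en-1-ol | CC(C)(C)[Si](C)(C)OC/C(C)=C/CO | intermediate
5 | (2E)-4-[(tert-butyldimethylsilyl)oxy]-3-methylbut-2-enal | CC(C)(C)[Si](C)(C)OC/C(C)=C/C=O | intermediate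
6 | (4S)-4-benzyl-1,3-oxazolidin-2-one | O=C1N[C@@H](Cc2ccccc2)CO1 | starting material
7 | 3-methylbutanoyl chloride | CC(C)CC(Cl)=O | starting material
8 | (4S)-4-benzyl-3-(3-methylbutanoyl)-1,3-oxazolidin-2-one | CC(C)CC(=O)N1[C@@H](Cc2ccccc2)COC1=O | intermediate
9 | dibutylboron (Z)-enolate of 8 | CC(C)/C=C(\OB(CCCC)CCCC)N1[C@@H](Cc2ccccc2)COC1=O | intermediate
10 | (4S)-4-benzyl-3-[(2S,3R,4E)-6-[(tert-butyldimethylsilyl)oxy]-3-hydroxy-5-methyl-2-(propan-2-yl)hex-4-enoyl]-1,3-oxazolidin-2-one | CC(C)[C@H](C(=O)N1[C@@H](Cc2ccccc2)COC1=O)[C@H](O)/C=C(\C)CO[Si](C)(C)C(C)(C)C | intermediate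
11 | (2R,3R,4E)-6-[(tert-butyldimethylsilyl)oxy]-5-methyl-2-(propan-2-yl)hex-4-ene-1,3-diol | CC(C)[C@H](CO)[C@H](O)/C=C(\C)CO[Si](C)(C)C(C)(C)C | intermediate
12 | (2S,4R,5R)-4-[(1E)-3-[(tert-butyldimethylsilyl)oxy]-2-methylprop-1-en-1-yl]-2-(4-methoxyphenyl)-5-(propan-2-yl)-1,3-dioxane | CC(C)[C@@H]1CO[C@H](c2ccc(OC)cc2)O[C@@H]1/C=C(\C)CO[Si](C)(C)C(C)(C)C | intermediate
13 | (2R,3R,4E)-6-[(tert-butyldimethylsilyl)oxy]-3-[(4-methoxybenzyl)oxy]-5-methyl-2-(propan-2-yl)hex-4-en-1-ol | CC(C)[C@H](CO)[C@H](OCc1ccc(OC)cc1)/C=C(\C)CO[Si](C)(C)C(C)(C)C | intermediate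
14 | (2S,3R,4E)-6-[(tert-butyldimethylsilyl)oxy]-3-[(4-methoxybenzyl)oxy]-5-methyl-2-(propan-2-yl)hex-4-enal | CC(C)[C@H](C=O)[C@H](OCc1ccc(OC)cc1)/C=C(\C)CO[Si](C)(C)C(C)(C)C | intermediate
15 | methyl 3-methylbut-2-enoate | COC(=O)C=C(C)C | starting material
16 | lithium dienolate of 15 (lithium 1-methoxy-3-methylbuta-1,3-dien-1-olate) | [Li+].[O-]C(OC)=CC(C)=C | intermediate
17 | 1-methoxy-3-methyl-1-(trimethylsilyloxy)buta-1,3-diene (C1=C2 isomer mixture) | COC(O[Si](C)(C)C)=CC(C)=C | intermediate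
18 | methyl (2E,5R,6R,7R,8E)-10-[(tert-butyldimethylsilyl)oxy]-5-hydroxy-7-[(4-methoxybenzyl)oxy]-3,9-dimethyl-6-(propan-2-yl)deca-2,8-dienoate | CC(C)(C)[Si](C)(C)OC/C(C)=C/[C@@H](OCc1ccc(OC)cc1)[C@H](C(C)C)[C@H](O)C/C(C)=C/C(=O)OC | intermediate
19 | methyl (2E,5R,6S,7R,8E)-5,10-bis[(tert-butyldimethylsilyl)oxy]-7-[(4-methoxybenzyl)oxy]-3,9-dimethyl-6-(propan-2-yl)deca-2,8-dienoate | CC(C)(C)[Si](C)(C)OC/C(C)=C/[C@@H](OCc1ccc(OC)cc1)[C@H](C(C)C)[C@H](O[Si](C)(C)C(C)(C)C)C/C(C)=C/C(=O)OC | intermediate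
20 | (2E,5R,6S,7R,8E)-5,10-bis[(tert-butyldimethylsilyl)oxy]-7-[(4-methoxybenzyl)oxy]-3,9-dimethyl-6-(propan-2-yl)deca-2,8-dien-1-ol | CC(C)(C)[Si](C)(C)OC/C(C)=C/[C@@H](OCc1ccc(OC)cc1)[C@H](C(C)C)[C@H](O[Si](C)(C)C(C)(C)C)C/C(C)=C/CO | intermediate
21 | (2E,5R,6S,7R,8E)-1-chloro analogue of 20 (C1–Cl in place of C1–OH) | CC(C)(C)[Si](C)(C)OC/C(C)=C/[C@@H](OCc1ccc(OC)cc1)[C@H](C(C)C)[C@H](O[Si](C)(C)C(C)(C)C)C/C(C)=C/CCl | intermediate
22 | {[(2E,5R,6S,7R,8E)-5,10-bis[(tert-butyldimethylsilyl)oxy]-7-[(4-methoxybenzyl)oxy]-3,9-dimethyl-6-(propan-2-yl)deca-2,8-dien-1-yl]sulfonyl}benzene | CC(C)(C)[Si](C)(C)OC/C(C)=C/[C@@H](OCc1ccc(OC)cc1)[C@H](C(C)C)[C@H](O[Si](C)(C)C(C)(C)C)C/C(C)=C/CS(=O)(=O)c1ccccc1 | intermediate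
23 | (2E,4R,5S,6R,8E)-6-[(tert-butyldimethylsilyl)oxy]-4-[(4-methoxybenzyl)oxy]-2,8-dimethyl-10-(phenylsulfonyl)-5-(propan-2-yl)deca-2,8-dien-1-ol | OC/C(C)=C/[C@@H](OCc1ccc(OC)cc1)[C@H](C(C)C)[C@H](O[Si](C)(C)C(C)(C)C)C/C(C)=C/CS(=O)(=O)c1ccccc1 | intermediate
24 | {[(2E,5R,6S,7R,8E)-10-chloro-5-[(tert-butyldimethylsilyl)oxy]-7-[(4-methoxybenzyl)oxy]-3,9-dimethyl-6-(propan-2-yl)deca-2,8-dien-1-yl]sulfonyl}benzene | ClC/C(C)=C/[C@@H](OCc1ccc(OC)cc1)[C@H](C(C)C)[C@H](O[Si](C)(C)C(C)(C)C)C/C(C)=C/CS(=O)(=O)c1ccccc1 | intermediate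
25 | potassium salt of 24 deprotonated at the carbon α to sulfur (C2) | ClC/C(C)=C/[C@@H](OCc1ccc(OC)cc1)[C@H](C(C)C)[C@H](O[Si](C)(C)C(C)(C)C)C/C(C)=C/[CH-]S(=O)(=O)c1ccccc1.[K+] | intermediate
26 | (1(10)E,4E,6R,7S,8R)-6-[(4-methoxybenzyl)oxy]-2-(phenylsulfonyl)-8-[(tert-butyldimethylsilyl)oxy]germacra-1(10),4-diene (C2 epimers) | COc1ccc(CO[C@H]2[C@H](C(C)C)[C@H](O[Si](C)(C)C(C)(C)C)C/C(C)=C/C(S(=O)(=O)c3ccccc3)C/C(C)=C/2)cc1 | intermediate
27 | (1(10)E,4E,6R,7S,8R)-6-[(4-methoxybenzyl)oxy]-8-[(tert-butyldimethylsilyl)oxy]germacra-1(10),4-diene | COc1ccc(CO[C@H]2[C@H](C(C)C)[C@H](O[Si](C)(C)C(C)(C)C)C/C(C)=C/CC/C(C)=C/2)cc1 | intermediate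
28 | (1(10)E,4E,6R,7S,8R)-8-[(tert-butyldimethylsilyl)oxy]germacra-1(10),4-dien-6-ol | O[C@H]1[C@H](C(C)C)[C@H](O[Si](C)(C)C(C)(C)C)C/C(C)=C/CC/C(C)=C/1 | intermediate
29 | (1(10)E,4R,5R,6S,7S,8R)-8-[(tert-butyldimethylsilyl)oxy]-4,5-epoxygermacr-1(10)-en-6-ol | O[C@H]1[C@H](C(C)C)[C@H](O[Si](C)(C)C(C)(C)C)C/C(C)=C/CC[C@@]2(C)O[C@H]12 | intermediate
30 | 3,4,5-trimethoxybenzoyl chloride | COc1cc(C(Cl)=O)cc(OC)c1OC | starting material
31 | (1(10)E,4R,5R,6S,7S,8R)-8-[(tert-butyldimethylsilyl)oxy]-4,5-epoxygermacr-1(10)-en-6-yl 3,4,5-trimethoxybenzoate | COc1cc(C(=O)O[C@H]2[C@H](C(C)C)[C@H](O[Si](C)(C)C(C)(C)C)C/C(C)=C/CC[C@@]3(C)O[C@H]23)cc(OC)c1OC | intermediate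
32 | (1(10)E,4R,5R,6S,7R,8R)-8-hydroxy-4,5-epoxygermacr-1(10)-en-6-yl 3,4,5-trimethoxybenzoate | COc1cc(C(=O)O[C@H]2[C@H](C(C)C)[C@H](O)C/C(C)=C/CC[C@@]3(C)O[C@H]23)cc(OC)c1OC | target

**Step count and risk**

Total steps: 23. Longest linear sequence: 21 (steps 1–4, 6–10, 12–23); steps 5 and 11 are one-step side branches. The ring-containing intermediates 26–29 should be kept below about 40 °C and away from acid.

Most likely to fail: step 18 (ring closure), step 19 (desulfonylation without moving C1=C10) and step 12 (C8 selectivity and γ-regiochemistry).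

Fallback for step 12. If the chelated vinylogous aldol gives poor C8 selectivity or α-attack, the route sets out from aldehyde 14 and sets C8 under reagent control. Allenylboration with B-allenyldiisopinocampheylborane (Et2O, −78 °C, then NaOH/H2O2) gives homopropargylic alcohol F1. The Ipc antipode needed is the one that attacks the Re face of C8, which is the (−)-α-pinene-derived reagent by analogy with allylboration; this should be confirmed by Mosher analysis. TBSOTf/2,6-lutidine gives silyl ether F2. Zirconium-catalysed carboalumination (AlMe3, Cp2ZrCl2 cat., DCM, 0 °C) adds methyl and aluminium syn across the alkyne with methyl on the internal carbon, giving (E)-alkenyldimethylalane F3. Trapping with ClCO2Me returns the route at ester 19, with the E-C1=C10 geometry fixed by the syn-carbometallation.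

Fallback for step 18. If the sulfonyl carbanion does not close the ring, a more nucleophilic thioether-stabilised allyllithium is used, setting out from allylic alcohol 20. PhSSPh/n-Bu3P gives allyl phenyl sulfide F4. CSA/MeOH frees the C3 alcohol F5, and MsCl/LiCl/collidine gives allylic chloride F6. n-BuLi/DABCO in THF at −78 °C and 2 mM generates α-lithio sulfide F7, which cyclises by α-alkylation to macrocyclic sulfide F8. Chemoselective sulfur oxidation with (NH4)6Mo7O24 (cat.)/H2O2 in EtOH at 0 °C leaves the trisubstituted olefins alone and returns the route at sulfone 26.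

Fallback for step 19. If hydride desulfonylation scrambles the C1=C10 olefin, the sulfone is avoided altogether, again setting out from allylic alcohol 20. CSA/MeOH removes the primary silyl group to give diol F9. MsCl/Et3N then LiBr (THF, −40 → 0 °C) gives bis-allylic dibromide F10. Reductive cyclisation with zerovalent nickel (Ni(cod)2, DMF, slow addition, 25–40 °C) joins the two primary allylic termini (C2–C3) and returns the route directly at 27. The known weakness of this coupling is partial E/Z scrambling through the π-allylnickel intermediates.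

Further compounds
F1 | step 12 | (4R,5R,6R,7E)-9-[(tert-butyldimethylsilyl)oxy]-6-[(4-methoxybenzyl)oxy]-8-methyl-5-(propan-2-yl)non-7-en-1-yn-4-ol | CC(C)(C)[Si](C)(C)OC/C(C)=C/[C@@H](OCc1ccc(OC)cc1)[C@H](C(C)C)[C@H](O)CC#C
F2 | step 12 | (4R,5S,6R,7E)-4,9-bis[(tert-butyldimethylsilyl)oxy]-6-[(4-methoxybenzyl)oxy]-8-methyl-5-(propan-2-yl)non-7-en-1-yne | CC(C)(C)[Si](C)(C)OC/C(C)=C/[C@@H](OCc1ccc(OC)cc1)[C@H](C(C)C)[C@H](O[Si](C)(C)C(C)(C)C)CC#C
F3 | step 12 | (1E)-alkenyldimethylalane from F2 (AlMe2 on the terminal carbon, methyl on the internal carbon) | CC(C)(C)[Si](C)(C)OC/C(C)=C/[C@@H](OCc1ccc(OC)cc1)[C@H](C(C)C)[C@H](O[Si](C)(C)C(C)(C)C)C/C(C)=C/[Al](C)C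
F4 | step 18 | {[(2E,5R,6S,7R,8E)-5,10-bis[(tert-butyldimethylsilyl)oxy]-7-[(4-methoxybenzyl)oxy]-3,9-dimethyl-6-(propan-2-yl)deca-2,8-dien-1-yl]sulfanyl}benzene | CC(C)(C)[Si](C)(C)OC/C(C)=C/[C@@H](OCc1ccc(OC)cc1)[C@H](C(C)C)[C@H](O[Si](C)(C)C(C)(C)C)C/C(C)=C/CSc1ccccc1
F5 | step 18 | (2E,4R,5S,6R,8E)-6-[(tert-butyldimethylsilyl)oxy]-4-[(4-methoxybenzyl)oxy]-2,8-dimethyl-10-(phenylsulfanyl)-5-(propan-2-yl)deca-2,8-dien-1-ol | OC/C(C)=C/[C@@H](OCc1ccc(OC)cc1)[C@H](C(C)C)[C@H](O[Si](C)(C)C(C)(C)C)C/C(C)=C/CSc1ccccc1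
F6 | step 18 | {[(2E,5R,6S,7R,8E)-10-chloro-5-[(tert-butyldimethylsilyl)oxy]-7-[(4-methoxybenzyl)oxy]-3,9-dimethyl-6-(propan-2-yl)deca-2,8-dien-1-yl]sulfanyl}benzene | ClC/C(C)=C/[C@@H](OCc1ccc(OC)cc1)[C@H](C(C)C)[C@H](O[Si](C)(C)C(C)(C)C)C/C(C)=C/CSc1ccccc1
F7 | step 18 | lithium salt of F6 deprotonated at the carbon α to sulfur (C2) | ClC/C(C)=C/[C@@H](OCc1ccc(OC)cc1)[C@H](C(C)C)[C@H](O[Si](C)(C)C(C)(C)C)C/C(C)=C/[CH-]Sc1ccccc1.[Li+]
F8 | step 18 | (1(10)E,4E,6R,7S,8R)-6-[(4-methoxybenzyl)oxy]-2-(phenylsulfanyl)-8-[(tert-butyldimethylsilyl)oxy]germacra-1(10),4-diene (C2 epimers) | COc1ccc(CO[C@H]2[C@H](C(C)C)[C@H](O[Si](C)(C)C(C)(C)C)C/C(C)=C/C(Sc3ccccc3)C/C(C)=C/2)cc1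
F9 | step 19 | (2E,4R,5S,6R,8E)-6-[(tert-butyldimethylsilyl)oxy]-4-[(4-methoxybenzyl)oxy]-2,8-dimethyl-5-(propan-2-yl)deca-2,8-diene-1,10-diol | OC/C(C)=C/[C@@H](OCc1ccc(OC)cc1)[C@H](C(C)C)[C@H](O[Si](C)(C)C(C)(C)C)C/C(C)=C/CO
F10 | step 19 | (2E,4R,5S,6R,8E)-1,10-dibromo-6-[(tert-butyldimethylsilyl)oxy]-4-[(4-methoxybenzyl)oxy]-2,8-dimethyl-5-(propan-2-yl)deca-2,8-diene | BrC/C(C)=C/[C@@H](OCc1ccc(OC)cc1)[C@H](C(C)C)[C@H](O[Si](C)(C)C(C)(C)C)C/C(C)=C/CBr
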